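## Retrosynthetic overview

1. The target comes from one hydrogenolysis that removes seven benzyl ethers and a blocking bromine from a (2R)-8-bromoflavanone.
2. Flavanone ring C (O1–C2 bond and the only stereocentre) comes from an enantioselective 6-endo oxa-Michael closure of a 2'-hydroxychalcone (key step, new); the chalcone comes from a Claisen–Schmidt condensation of a biaryl methyl ketone with 4-(benzyloxy)benzaldehyde.
3. The biaryl bond (flavanone C6 to luteolin C6') comes from a borylation/Suzuki coupling of a 6'-bromoflavone with an iodoacetophenone. Bromine blocks the site next to its free OH, so the aryl group ends up para to the cyclising oxygen (6-linked, not 8-linked).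
4. The flavone ring comes from an I2/DMSO oxidative C–O cyclisation of a 2'-hydroxychalcone made from 2'-hydroxy-4',6'-bis(benzyloxy)acetophenone and 4,5-bis(benzyloxy)-2-bromobenzaldehyde.
5. Ring order: flavone pyranone first, biaryl second, flavanone pyranone last, so the stereocentre is set after every basic step.

Assumption: the target SMILES defines no biaryl axis (two OH groups flank it), so only C-2 of the flavanone, which is R, is controlled; slowly rotating atropisomers of the benzylated intermediates are carried as mixtures and converge on deprotection.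

Catalyst B (step 8, not a numbered compound): the bifunctional iminophosphorane–thiourea 1-[3,5-bis(trifluoromethyl)phenyl]-3-[(2S)-3,3-dimethyl-1-{[tris(4-methoxyphenyl)-λ5-phosphanylidene]amino}butan-2-yl]thiourea, SMILES COc1ccc(cc1)P(=NC[C@@H](NC(=S)Nc1cc(cc(c1)C(F)(F)F)C(F)(F)F)C(C)(C)C)(c1ccc(OC)cc1)c1ccc(OC)cc1, or its mirror image from D-tert-leucine. The antipode that delivers Re-face attack (2R product) is used; which one that is has to be settled in the first run.

## Route

Step 1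
Reactants: 1 3,4-bis(benzyloxy)benzaldehyde
Product: 2 4,5-bis(benzyloxy)-2-bromobenzaldehyde
Conditions: Br2 (1.05 equiv), NaOAc (1.5 equiv), AcOH, 20 °C, 3 h
Reagents that add atoms: bromine, BrBr
Why: Electrophilic aromatic bromination goes para to the 3-benzyloxy group and ortho to the formyl group, as in the veratraldehyde series, and NaOAc takes up HBr so the benzyl ethers survive.

Step 2
Reactants: 2 4,5-bis(benzyloxy)-2-bromobenzaldehyde; 3 1-[2,4-bis(benzyloxy)-6-hydroxyphenyl]ethan-1-one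
Product: 4 (E)-1-[2,4-bis(benzyloxy)-6-hydroxyphenyl]-3-[4,5-bis(benzyloxy)-2-bromophenyl]prop-2-en-1-one
Conditions: 2 (1.1 equiv), KOH (50% aq, 10 equiv), EtOH–THF 2:1, 25 °C, 24 h; cold 1 M HCl to pH 5
Reagents that add atoms: none
Why: Claisen–Schmidt condensation, in which the methyl ketone enolate adds to the non-enolisable aldehyde and E1cB dehydration gives the E-enone.

Step 3
Reactants: 4 (E)-1-[2,4-bis(benzyloxy)-6-hydroxyphenyl]-3-[4,5-bis(benzyloxy)-2-bromophenyl]prop-2-en-1-one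
Product: 5 5,7-bis(benzyloxy)-2-[4,5-bis(benzyloxy)-2-bromophenyl]-4H-chromen-4-one
Conditions: I2 (10 mol %), DMSO, 120 °C, 3 h
Reagents that add atoms: none
Why: Iodine-catalysed oxidative cyclisation of a 2'-hydroxychalcone (oxa-Michael closure forming O1–C2, α-iodination and loss of HI, with DMSO re-oxidising iodide) is the standard flavone synthesis and tolerates aryl benzyl ethers and the aryl bromide.

Step 4
Reactants: 3 1-[2,4-bis(benzyloxy)-6-hydroxyphenyl]ethan-1-one
Product: 6 1-[4,6-bis(benzyloxy)-3-bromo-2-hydroxyphenyl]ethan-1-one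
Conditions: NBS (1.0 equiv), i-Pr2NH (10 mol %), CH2Cl2, 0 °C, 1 h; recrystallise
Reagents that add atoms: N-bromosuccinimide, O=C1CCC(=O)N1Br
Why: Amine-catalysed ortho-bromination of a phenol, in which the chelated OH directs the electrophile to the adjacent carbon, blocks the site that would otherwise lead to an 8-linked flavanone (check: the remaining ring H shows NOE contacts to both OCH2Ph groups).

Step 5
Reactants: 6 1-[4,6-bis(benzyloxy)-3-bromo-2-hydroxyphenyl]ethan-1-one
Product: 7 1-[4,6-bis(benzyloxy)-3-bromo-2-hydroxy-5-iodophenyl]ethan-1-one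
Conditions: NIS (1.1 equiv), CF3CO2H (20 mol %), MeCN–CH2Cl2, 20 °C, 4 h
Reagents that add atoms: N-iodosuccinimide, O=C1CCC(=O)N1I
Why: Acid-activated electrophilic iodination can only take the single remaining ring position, which lies between the two benzyloxy groups and para to the OH, so the regiochemistry is fixed.

Step 6
Reactants: 5 5,7-bis(benzyloxy)-2-[4,5-bis(benzyloxy)-2-bromophenyl]-4H-chromen-4-one; 7 1-[4,6-bis(benzyloxy)-3-bromo-2-hydroxy-5-iodophenyl]ethan-1-one
Product: 9 1-{4,6-bis(benzyloxy)-3-bromo-2-hydroxy-5-[4,5-bis(benzyloxy)-2-(5,7-bis(benzyloxy)-4-oxo-4H-chromen-2-yl)phenyl]phenyl}ethan-1-one, via flavone pinacol boronate 8 (not isolated)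
Conditions: 5 (1.25 equiv), B2pin2 (1.3 equiv), Pd(dppf)Cl2 (4 mol %), KOAc (3 equiv), 1,4-dioxane, 90 °C, 4 h; then 7 (1.0 equiv), Pd(OAc)2 (5 mol %), SPhos (10 mol %), 3 M aq K3PO4 (4 equiv), 80 °C, 12 h
Reagents that add atoms: none
Why: One-pot Miyaura borylation and Suzuki–Miyaura coupling, in which zerovalent palladium inserts far faster into the aryl iodide of 7 than into its bromide (which sits next to a phenoxide) and the dialkylbiarylphosphine ligand carries the tri-ortho-substituted reductive elimination.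

Step 7
Reactants: 9 1-{4,6-bis(benzyloxy)-3-bromo-2-hydroxy-5-[4,5-bis(benzyloxy)-2-(5,7-bis(benzyloxy)-4-oxo-4H-chromen-2-yl)phenyl]phenyl}ethan-1-one; 10 4-(benzyloxy)benzaldehyde
Product: 11 (E)-1-{4,6-bis(benzyloxy)-3-bromo-2-hydroxy-5-[4,5-bis(benzyloxy)-2-(5,7-bis(benzyloxy)-4-oxo-4H-chromen-2-yl)phenyl]phenyl}-3-[4-(benzyloxy)phenyl]prop-2-en-1-one
Conditions: 10 (1.5 equiv), KOH (50% aq, 8 equiv), EtOH–THF 1:1, 25 °C, 36 h; cold 1 M HCl to pH 5; chalcone freed from any cyclised material on silica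
Reagents that add atoms: none
Why: Claisen–Schmidt condensation of the only enolisable ketone with a non-enolisable aldehyde gives the E-chalcone, which stays open as its phenoxide in base while the flavone unit is inert at room temperature.

Step 8
Reactants: 11 (E)-1-{4,6-bis(benzyloxy)-3-bromo-2-hydroxy-5-[4,5-bis(benzyloxy)-2-(5,7-bis(benzyloxy)-4-oxo-4H-chromen-2-yl)phenyl]phenyl}-3-[4-(benzyloxy)phenyl]prop-2-en-1-one
Product: 12 (2R)-5,7-bis(benzyloxy)-2-[4-(benzyloxy)phenyl]-6-[4,5-bis(benzyloxy)-2-(5,7-bis(benzyloxy)-4-oxo-4H-chromen-2-yl)phenyl]-8-bromo-2,3-dihydro-4H-chromen-4-one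
Conditions: catalyst B (10 mol %), toluene–CH2Cl2 4:1, −20 °C, 36 h; AcOH quench, silica plug
Reagents that add atoms: none
Why: Proposed new method: an enantioselective intramolecular oxa-Michael addition in which the strongly basic iminophosphorane of catalyst B deprotonates the acidic, bromine-flanked phenol to a tight chiral iminophosphonium phenoxide ion pair while the thiourea N–H groups bind the enone carbonyl, so the phenoxide closes 6-endo-trig onto the Re face of C-β (C–O bond and 2R centre formed together) and the enolate is protonated by the iminophosphonium to turn the catalyst over; the flanking benzyloxy group twists the enone and makes closure exergonic, which keeps retro-oxa-Michael racemisation slow at −20 °C; the closest known reaction types are the iminophosphorane-catalysed intramolecular oxa-Michael addition of alcohols to unsaturated esters and amides and the tertiary amine–thiourea cyclisation of ester-activated 2'-hydroxychalcones, neither shown for an unactivated, electron-rich, fully substituted chalcone.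

Step 9
Reactants: 12 (2R)-5,7-bis(benzyloxy)-2-[4-(benzyloxy)phenyl]-6-[4,5-bis(benzyloxy)-2-(5,7-bis(benzyloxy)-4-oxo-4H-chromen-2-yl)phenyl]-8-bromo-2,3-dihydro-4H-chromen-4-one
Product: 13 (2R)-6-[2-(5,7-dihydroxy-4-oxo-4H-chromen-2-yl)-4,5-dihydroxyphenyl]-5,7-dihydroxy-2-(4-hydroxyphenyl)-2,3-dihydro-4H-chromen-4-one
Conditions: H2 (1 atm), 10% Pd/C, NaOAc (1.5 equiv), THF–MeOH 1:1, 20 °C, 6–12 h
Reagents that add atoms: none
Why: Catalytic hydrogenolysis cleaves the seven aryl benzyl ethers and, in the same operation, the blocking aryl bromide (hydrodehalogenation, HBr taken up by NaOAc) under near-neutral conditions that neither open the flavanone ring (C-2 stays R) nor reduce the flavone.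

## Compound list

1 | 3,4-bis(benzyloxy)benzaldehyde | O=Cc1ccc(OCc2ccccc2)c(OCc2ccccc2)c1 | starting material
2 | 4,5-bis(benzyloxy)-2-bromobenzaldehyde | O=Cc1cc(OCc2ccccc2)c(OCc2ccccc2)cc1Br | intermediate
3 | 1-[2,4-bis(benzyloxy)-6-hydroxyphenyl]ethan-1-one (2'-hydroxy-4',6'-bis(benzyloxy)acetophenone) | CC(=O)c1c(O)cc(OCc2ccccc2)cc1OCc1ccccc1 | starting material
4 | (E)-1-[2,4-bis(benzyloxy)-6-hydroxyphenyl]-3-[4,5-bis(benzyloxy)-2-bromophenyl]prop-2-en-1-one | O=C(/C=C/c1cc(OCc2ccccc2)c(OCc2ccccc2)cc1Br)c1c(O)cc(OCc2ccccc2)cc1OCc1ccccc1 | intermediate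
5 | 5,7-bis(benzyloxy)-2-[4,5-bis(benzyloxy)-2-bromophenyl]-4H-chromen-4-one | O=c1cc(-c2cc(OCc3ccccc3)c(OCc3ccccc3)cc2Br)oc2cc(OCc3ccccc3)cc(OCc3ccccc3)c12 | intermediate
6 | 1-[4,6-bis(benzyloxy)-3-bromo-2-hydroxyphenyl]ethan-1-one | CC(=O)c1c(O)c(Br)c(OCc2ccccc2)cc1OCc1ccccc1 | intermediate
7 | 1-[4,6-bis(benzyloxy)-3-bromo-2-hydroxy-5-iodophenyl]ethan-1-one | CC(=O)c1c(O)c(Br)c(OCc2ccccc2)c(I)c1OCc1ccccc1 | intermediate
8 | 5,7-bis(benzyloxy)-2-[4,5-bis(benzyloxy)-2-(4,4,5,5-tetramethyl-1,3,2-dioxaborolan-2-yl)phenyl]-4H-chromen-4-one | CC1(C)OB(c2cc(OCc3ccccc3)c(OCc3ccccc3)cc2-c2cc(=O)c3c(OCc4ccccc4)cc(OCc4ccccc4)cc3o2)OC1(C)C | intermediate (not isolated)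
9 | 1-{4,6-bis(benzyloxy)-3-bromo-2-hydroxy-5-[4,5-bis(benzyloxy)-2-(5,7-bis(benzyloxy)-4-oxo-4H-chromen-2-yl)phenyl]phenyl}ethan-1-one | CC(=O)c1c(O)c(Br)c(OCc2ccccc2)c(-c2cc(OCc3ccccc3)c(OCc3ccccc3)cc2-c2cc(=O)c3c(OCc4ccccc4)cc(OCc4ccccc4)cc3o2)c1OCc1ccccc1 | intermediate
10 | 4-(benzyloxy)benzaldehyde | O=Cc1ccc(OCc2ccccc2)cc1 | starting material
11 | (E)-1-{4,6-bis(benzyloxy)-3-bromo-2-hydroxy-5-[4,5-bis(benzyloxy)-2-(5,7-bis(benzyloxy)-4-oxo-4H-chromen-2-yl)phenyl]phenyl}-3-[4-(benzyloxy)phenyl]prop-2-en-1-one | O=C(/C=C/c1ccc(OCc2ccccc2)cc1)c1c(O)c(Br)c(OCc2ccccc2)c(-c2cc(OCc3ccccc3)c(OCc3ccccc3)cc2-c2cc(=O)c3c(OCc4ccccc4)cc(OCc4ccccc4)cc3o2)c1OCc1ccccc1 | intermediate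
12 | (2R)-5,7-bis(benzyloxy)-2-[4-(benzyloxy)phenyl]-6-[4,5-bis(benzyloxy)-2-(5,7-bis(benzyloxy)-4-oxo-4H-chromen-2-yl)phenyl]-8-bromo-2,3-dihydro-4H-chromen-4-one | O=C1C[C@H](c2ccc(OCc3ccccc3)cc2)Oc2c(Br)c(OCc3ccccc3)c(-c3cc(OCc4ccccc4)c(OCc4ccccc4)cc3-c3cc(=O)c4c(OCc5ccccc5)cc(OCc5ccccc5)cc4o3)c(OCc3ccccc3)c21 | intermediate
13 | (2R)-6-[2-(5,7-dihydroxy-4-oxo-4H-chromen-2-yl)-4,5-dihydroxyphenyl]-5,7-dihydroxy-2-(4-hydroxyphenyl)-2,3-dihydro-4H-chromen-4-one | O=C1C[C@H](c2ccc(O)cc2)Oc2cc(O)c(-c3cc(O)c(O)cc3-c3cc(=O)c4c(O)cc(O)cc4o3)c(O)c21 | target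

## Step count and risks

Total steps: 9. Longest linear sequence: 7 (steps 1, 2, 3, 6, 7, 8, 9); the second branch (steps 4, 5) joins at step 6.

**Step 8 (the proposed new cyclisation).** The β-aryl enone is electron-rich and the bromophenoxide is a stabilised nucleophile, so the reaction may be slow. The same base can reopen the product, which erodes ee if the run is not quenched at full conversion. The sense of induction is unknown until the first run (chiral HPLC and CD of 12). The fallback uses known chemistry; it sets out from 9 and comes back at 12. Compound 9 is C-carboxylated through its dilithio species (LiN(SiMe3)2, THF, −78 °C, then Boc2O) to the tert-butyl β-keto ester F1. Knoevenagel condensation with 10 (piperidine/AcOH cat., toluene, 4 Å sieves, 20 °C) gives the alkylidene β-keto ester F2. The known cinchona tertiary amine–thiourea oxa-Michael cyclisation of such ester-activated chalcones (quinidine- or quinine-derived catalyst, the pseudo-enantiomer giving 2R; toluene, −25 °C) gives the tert-butyl flavanone-3-carboxylate F3. TsOH in toluene at 80 °C then cleaves the tert-butyl ester and decarboxylates to return 12.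

**Step 6 (hindered borylation/Suzuki).** The ortho-chromonyl boronate 8 can protodeboronate before it transmetalates, and the iodide of 7 is flanked by two benzyloxy groups. The fallback drops boron; it sets out from 5 and comes back at 9. Compound 5 is converted with Me6Sn2 and Pd(PPh3)4 (toluene, 100 °C) into the arylstannane F4. F4 is then coupled with 7 under copper-assisted Stille conditions (Pd(P(t-Bu)3)2, CuI, CsF, DMF, 45 °C), a base-free transmetalation that suits crowded biaryls, to give 9.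

**Step 9 (global hydrogenolysis).** Long exposure to Pd/C and H2 may also cleave the benzylic C2–O1 bond of the flavanone or leave bromine behind. The fallback separates the two tasks without palladium; it sets out from 12 and comes back at 13. Radical hydrodebromination ((Me3Si)3SiH, AIBN, toluene, 80 °C) gives the bromine-free heptabenzyl ether F5. BCl3 with pentamethylbenzene as benzyl-cation scavenger (CH2Cl2, −78 °C) then removes all seven benzyl groups non-reductively to give 13.

Further compounds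
F1 | step 8 | tert-butyl 3-{4,6-bis(benzyloxy)-3-bromo-2-hydroxy-5-[4,5-bis(benzyloxy)-2-(5,7-bis(benzyloxy)-4-oxo-4H-chromen-2-yl)phenyl]phenyl}-3-oxopropanoate | CC(C)(C)OC(=O)CC(=O)c1c(O)c(Br)c(OCc2ccccc2)c(-c2cc(OCc3ccccc3)c(OCc3ccccc3)cc2-c2cc(=O)c3c(OCc4ccccc4)cc(OCc4ccccc4)cc3o2)c1OCc1ccccc1
F2 | step 8 | tert-butyl 2-{4,6-bis(benzyloxy)-3-bromo-2-hydroxy-5-[4,5-bis(benzyloxy)-2-(5,7-bis(benzyloxy)-4-oxo-4H-chromen-2-yl)phenyl]benzoyl}-3-[4-(benzyloxy)phenyl]prop-2-enoate (E/Z mixture) | CC(C)(C)OC(=O)C(=Cc1ccc(OCc2ccccc2)cc1)C(=O)c1c(O)c(Br)c(OCc2ccccc2)c(-c2cc(OCc3ccccc3)c(OCc3ccccc3)cc2-c2cc(=O)c3c(OCc4ccccc4)cc(OCc4ccccc4)cc3o2)c1OCc1ccccc1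
F3 | step 8 | tert-butyl (2R)-5,7-bis(benzyloxy)-2-[4-(benzyloxy)phenyl]-6-[4,5-bis(benzyloxy)-2-(5,7-bis(benzyloxy)-4-oxo-4H-chromen-2-yl)phenyl]-8-bromo-4-oxochromane-3-carboxylate (C-3 epimers) | O=C1C(C(=O)OC(C)(C)C)[C@H](c2ccc(OCc3ccccc3)cc2)Oc2c(Br)c(OCc3ccccc3)c(-c3cc(OCc4ccccc4)c(OCc4ccccc4)cc3-c3cc(=O)c4c(OCc5ccccc5)cc(OCc5ccccc5)cc4o3)c(OCc3ccccc3)c21
F4 | step 6 | 5,7-bis(benzyloxy)-2-[4,5-bis(benzyloxy)-2-(trimethylstannyl)phenyl]-4H-chromen-4-one | C[Sn](C)(C)c1cc(OCc2ccccc2)c(OCc2ccccc2)cc1-c1cc(=O)c2c(OCc3ccccc3)cc(OCc3ccccc3)cc2o1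
F5 | step 9 | (2R)-5,7-bis(benzyloxy)-2-[4-(benzyloxy)phenyl]-6-[4,5-bis(benzyloxy)-2-(5,7-bis(benzyloxy)-4-oxo-4H-chromen-2-yl)phenyl]-2,3-dihydro-4H-chromen-4-one | O=C1C[C@H](c2ccc(OCc3ccccc3)cc2)Oc2cc(OCc3ccccc3)c(-c3cc(OCc4ccccc4)c(OCc4ccccc4)cc3-c3cc(=O)c4c(OCc5ccccc5)cc(OCc5ccccc5)cc4o3)c(OCc3ccccc3)c21
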